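Ring C is taken apart at the two bonds that meet at C2, O1–C2 and C2–C3. Since C2 is bonded to both the ring oxygen O1 and the carbinol carbon C3, it can arrive as a carbene carbon: the C8a phenol of ring A captures it, and the resulting oxonium ylide adds through C2 to an aldehyde carbon that becomes C3. One operation thus forms two bonds, closes ring C and sets the trans C2/C3 stereocentres. The partners are a ring A 2-hydroxyarylacetaldehyde (5-OMe, 7-O-silyl, 8-prenyl, stored as its lactol and made from a benzofuranone that tells the two phenols apart) and a 4-silyloxyphenyldiazomethane.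

Key step: step 11

Remark (numbering): flavan numbering is used for ring positions throughout.
Remark (phenol differentiation): silylating both phenols and then oxidising the side chain would leave no way to free the C8a hydroxyl alone. The C8a oxygen is therefore closed into a five-membered lactone with the C4a acetic acid chain, only the C7 phenol is silylated, and reduction of the lactone gives the key-step precursor directly.
Remark (diazo delivery): a stoichiometric sulfonylhydrazone salt is basic enough to neutralise the phosphoric acid co-catalyst. The diazo compound is therefore made by neutral oxidation of the hydrazone and added as a base-free solution; the 4'-oxygen carries a triisopropylsilyl group so that it survives hydrazine.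
Assumption: the enantiomer of the phosphoric acid used is the one that leads to (2R,3S); the sense of induction cannot be predicted with confidence, and a first experiment would establish it.

Step 1
Reactants: 1 5-methoxyresorcinol
Product: 2 1-methoxy-3,5-bis(methoxymethoxy)benzene
Conditions: MOMCl, i-Pr2NEt, CH2Cl2, 0 °C to rt
Reagents that add atoms: chloromethyl methyl ether, COCCl
Why: Double O-alkylation of the phenols (Williamson-type acetal protection) installs two MOM ethers that also serve as the directing groups for both later ortho-lithiations.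

Step 2
Reactants: 2 1-methoxy-3,5-bis(methoxymethoxy)benzene; 3 prenyl bromide
Product: 5 5-methoxy-1,3-bis(methoxymethoxy)-2-(3-methylbut-2-en-1-yl)benzene, via aryllithium 4 (not isolated)
Conditions: n-BuLi, THF, 0 °C; then CuI (10 mol %), prenyl bromide, –78 °C to rt
Reagents that add atoms: prenyl bromide (compound 3), CC(C)=CCBr
Why: Directed ortho-metalation should occur at the position flanked by both MOM ethers (cooperative direction), and copper-catalysed SN2 allylation of the aryllithium then places the prenyl group at the future C8.

Step 3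
Reactants: 5 5-methoxy-1,3-bis(methoxymethoxy)-2-(3-methylbut-2-en-1-yl)benzene; 6 ethylene oxide
Product: 8 2-[6-methoxy-2,4-bis(methoxymethoxy)-3-(3-methylbut-2-en-1-yl)phenyl]ethan-1-ol, via aryllithium 7 (not isolated)
Conditions: n-BuLi, THF, 0 °C; then ethylene oxide (THF solution), –78 °C to rt; H2O quench
Reagents that add atoms: ethylene oxide (compound 6), C1CO1
Why: A second directed ortho-metalation at the only kind of ring C–H left (the two are equivalent by symmetry, each between OMOM and OMe) is followed by nucleophilic ring opening of the epoxide, which attaches C4 and C3 at the future C4a.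

Step 4
Reactants: 8 2-[6-methoxy-2,4-bis(methoxymethoxy)-3-(3-methylbut-2-en-1-yl)phenyl]ethan-1-ol
Product: 10 2-[6-methoxy-2,4-bis(methoxymethoxy)-3-(3-methylbut-2-en-1-yl)phenyl]acetic acid, via aldehyde 9 (not isolated)
Conditions: TEMPO (20 mol %), PhI(OAc)2, MeCN–H2O, rt
Reagents that add atoms: water, O
Why: Nitroxyl-catalysed (oxoammonium) oxidation of the primary alcohol proceeds through the aldehyde and its hydrate to the carboxylic acid and should leave the trisubstituted alkene, the acetals and the aryl ethers untouched.

Step 5
Reactants: 10 2-[6-methoxy-2,4-bis(methoxymethoxy)-3-(3-methylbut-2-en-1-yl)phenyl]acetic acid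
Product: 12 6-hydroxy-4-methoxy-7-(3-methylbut-2-en-1-yl)-1-benzofuran-2(3H)-one, via dihydroxy acid 11 (not isolated)
Conditions: 3 M aq. HCl, THF, 40 °C; extraction; then EDC·HCl, CH2Cl2, 0 °C to rt
Reagents that add atoms: none
Why: Acid-catalysed acetal hydrolysis frees both phenols, and carbodiimide-mediated lactonisation can close a five-membered ring only onto the ortho (C8a) hydroxyl, which leaves the C7 phenol as the single free OH.

Step 6
Reactants: 12 6-hydroxy-4-methoxy-7-(3-methylbut-2-en-1-yl)-1-benzofuran-2(3H)-one
Product: 13 6-(tert-butyldimethylsilyloxy)-4-methoxy-7-(3-methylbut-2-en-1-yl)-1-benzofuran-2(3H)-one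
Conditions: TBSCl, imidazole, DMF, 0 °C to rt
Reagents that add atoms: tert-butyldimethylsilyl chloride, CC(C)(C)[Si](C)(C)Cl
Why: Silylation of the only free hydroxyl (the C7 phenol) is a standard silyl ether formation and should be faster than any acyl transfer at the lactone at this temperature.

Step 7
Reactants: 13 6-(tert-butyldimethylsilyloxy)-4-methoxy-7-(3-methylbut-2-en-1-yl)-1-benzofuran-2(3H)-one
Product: 14 6-(tert-butyldimethylsilyloxy)-4-methoxy-7-(3-methylbut-2-en-1-yl)-2,3-dihydro-1-benzofuran-2-ol (racemic lactol)
Conditions: i-Bu2AlH (DIBAL-H), CH2Cl2, –78 °C; aq. potassium sodium tartrate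
Reagents that add atoms: none
Why: Partial reduction of a lactone to the lactol stops at the tetrahedral aluminium alkoxide at –78 °C; the lactol carbon is formed racemic, which is irrelevant because the lactol is the ring tautomer of the open-chain hydroxy aldehyde used next.

Step 8
Reactants: 15 4-hydroxybenzaldehyde
Product: 16 4-(triisopropylsilyloxy)benzaldehyde
Conditions: TIPSCl, imidazole, DMF, rt
Reagents that add atoms: triisopropylsilyl chloride, CC(C)[Si](Cl)(C(C)C)C(C)C
Why: Standard phenol silylation gives a silyl ether robust enough for the hydrazine used in the next step.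

Step 9
Reactants: 16 4-(triisopropylsilyloxy)benzaldehyde
Product: 17 (E)-4-(triisopropylsilyloxy)benzaldehyde hydrazone
Conditions: N2H4·H2O (excess), EtOH, 0 °C to rt; used at once
Reagents that add atoms: hydrazine hydrate, NN.O
Why: Condensation of the aldehyde with excess hydrazine gives the N-unsubstituted hydrazone, the excess suppressing azine formation.

Step 10
Reactants: 17 (E)-4-(triisopropylsilyloxy)benzaldehyde hydrazone
Product: 18 4-(triisopropylsilyloxy)phenyldiazomethane (kept as a cold, dried, titrated CH2Cl2 solution)
Conditions: activated MnO2, MgSO4, CH2Cl2, 0 °C, dark; cold filtration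
Reagents that add atoms: none
Why: Dehydrogenation of an aryl aldehyde hydrazone with MnO2 is a known neutral route to aryldiazomethanes and leaves no base or soluble by-product in the solution.

Step 11
Reactants: 14 6-(tert-butyldimethylsilyloxy)-4-methoxy-7-(3-methylbut-2-en-1-yl)-2,3-dihydro-1-benzofuran-2-ol; 18 4-(triisopropylsilyloxy)phenyldiazomethane
Product: 20 (2R,3S)-7-O-tert-butyldimethylsilyl-4'-O-triisopropylsilyl-8-prenylafzelechin 5-methyl ether, via hydroxy aldehyde 19 (not isolated)
Conditions: Rh2(OAc)4 (2 mol %), the enantiomer of 3,3'-bis(2,4,6-triisopropylphenyl)-1,1'-binaphthyl-2,2'-diyl hydrogen phosphate (10 mol %) that gives the (2R,3S) product, 4 Å molecular sieves, CH2Cl2, –40 °C; 18 added by syringe pump over several hours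
Reagents that add atoms: 4-(triisopropylsilyloxy)phenyldiazomethane (compound 18), [N-]=[N+]=Cc1ccc(O[Si](C(C)C)(C(C)C)C(C)C)cc1
Why: Proposed new method: Rh2(OAc)4 turns 18 into a rhodium carbene, the C8a phenol of open-chain tautomer 19 (released from lactol 14 by acid-catalysed ring–chain equilibration) adds to it to give a rhodium-associated oxonium ylide (O1–C2), and the ylide carbon C2 attacks the phosphoric-acid-bound aldehyde carbon C3 before the 1,2-proton shift can finish a plain O–H insertion (C2–C3). The closest known reaction type is the Rh2(OAc)4 and chiral phosphoric acid co-catalysed aldol-type trapping of oxonium ylides from aryldiazoacetates, including intramolecular trapping by tethered carbonyl groups; the new element is an ylide with no stabilising carbonyl group. Ring C closes in a 6-exo-trig mode. The relative configuration of C2 and C3 should come from a half-chair transition state with the aryl group and the forming C3–O bond pseudo-equatorial (2,3-trans), and the absolute configuration (2R,3S) from the chiral phosphate that bridges the aldehyde oxygen and the oxonium O–H. The step needs O–H capture to outrun cyclopropanation of the prenyl alkene and carbene dimerisation, and ring closure to outrun proton transfer; the first should be secured by the free phenol being far more nucleophilic toward the carbene than a hindered trisubstituted alkene and by the slow diazo addition, the second by the short tether that holds the activated aldehyde beside the ylide carbon.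

Step 12
Reactants: 20 (2R,3S)-7-O-tert-butyldimethylsilyl-4'-O-triisopropylsilyl-8-prenylafzelechin 5-methyl ether
Product: 21 8-prenylafzelechin 5-methyl ether, (2R,3S)
Conditions: n-Bu4NF (TBAF), AcOH, THF, 0 °C
Reagents that add atoms: none
Why: Fluoride-induced cleavage of both aryl silyl ethers, buffered with acetic acid so that the phenoxides are protonated at once, should leave C2, C3 and the prenyl group untouched.

Compound list
1 | 5-methoxyresorcinol (5-methoxybenzene-1,3-diol) | COc1cc(O)cc(O)c1 | starting material
2 | 1-methoxy-3,5-bis(methoxymethoxy)benzene | COCOc1cc(OC)cc(OCOC)c1 | intermediate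
3 | prenyl bromide (1-bromo-3-methylbut-2-ene) | CC(C)=CCBr | starting material
4 | [4-methoxy-2,6-bis(methoxymethoxy)phenyl]lithium | [Li]c1c(OCOC)cc(OC)cc1OCOC | intermediate
5 | 5-methoxy-1,3-bis(methoxymethoxy)-2-(3-methylbut-2-en-1-yl)benzene | COCOc1cc(OC)cc(OCOC)c1CC=C(C)C | intermediate
6 | ethylene oxide (oxirane) | C1CO1 | starting material
7 | [6-methoxy-2,4-bis(methoxymethoxy)-3-(3-methylbut-2-en-1-yl)phenyl]lithium | [Li]c1c(OC)cc(OCOC)c(CC=C(C)C)c1OCOC | intermediate
8 | 2-[6-methoxy-2,4-bis(methoxymethoxy)-3-(3-methylbut-2-en-1-yl)phenyl]ethan-1-ol | COc1cc(OCOC)c(CC=C(C)C)c(OCOC)c1CCO | intermediate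
9 | 2-[6-methoxy-2,4-bis(methoxymethoxy)-3-(3-methylbut-2-en-1-yl)phenyl]acetaldehyde | COc1cc(OCOC)c(CC=C(C)C)c(OCOC)c1CC=O | intermediate
10 | 2-[6-methoxy-2,4-bis(methoxymethoxy)-3-(3-methylbut-2-en-1-yl)phenyl]acetic acid | COc1cc(OCOC)c(CC=C(C)C)c(OCOC)c1CC(=O)O | intermediate
11 | 2-[2,4-dihydroxy-6-methoxy-3-(3-methylbut-2-en-1-yl)phenyl]acetic acid | COc1cc(O)c(CC=C(C)C)c(O)c1CC(=O)O | intermediate
12 | 6-hydroxy-4-methoxy-7-(3-methylbut-2-en-1-yl)-1-benzofuran-2(3H)-one | COc1cc(O)c(CC=C(C)C)c2OC(=O)Cc12 | intermediate
13 | 6-(tert-butyldimethylsilyloxy)-4-methoxy-7-(3-methylbut-2-en-1-yl)-1-benzofuran-2(3H)-one | COc1cc(O[Si](C)(C)C(C)(C)C)c(CC=C(C)C)c2OC(=O)Cc12 | intermediate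
14 | 6-(tert-butyldimethylsilyloxy)-4-methoxy-7-(3-methylbut-2-en-1-yl)-2,3-dihydro-1-benzofuran-2-ol (racemic lactol, ring tautomer of 19) | COc1cc(O[Si](C)(C)C(C)(C)C)c(CC=C(C)C)c2OC(O)Cc12 | intermediate
15 | 4-hydroxybenzaldehyde | O=Cc1ccc(O)cc1 | starting material
16 | 4-(triisopropylsilyloxy)benzaldehyde | O=Cc1ccc(O[Si](C(C)C)(C(C)C)C(C)C)cc1 | intermediate
17 | (E)-4-(triisopropylsilyloxy)benzaldehyde hydrazone | N/N=C/c1ccc(O[Si](C(C)C)(C(C)C)C(C)C)cc1 | intermediate
18 | 4-(triisopropylsilyloxy)phenyldiazomethane | [N-]=[N+]=Cc1ccc(O[Si](C(C)C)(C(C)C)C(C)C)cc1 | intermediate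
19 | 2-[4-(tert-butyldimethylsilyloxy)-2-hydroxy-6-methoxy-3-(3-methylbut-2-en-1-yl)phenyl]acetaldehyde (open-chain tautomer of 14) | COc1cc(O[Si](C)(C)C(C)(C)C)c(CC=C(C)C)c(O)c1CC=O | intermediate
20 | (2R,3S)-7-O-tert-butyldimethylsilyl-4'-O-triisopropylsilyl-8-prenylafzelechin 5-methyl ether | COc1cc(O[Si](C)(C)C(C)(C)C)c(CC=C(C)C)c2c1C[C@H](O)[C@@H](c1ccc(O[Si](C(C)C)(C(C)C)C(C)C)cc1)O2 | intermediate
21 | 8-prenylafzelechin 5-methyl ether, (2R,3S) | COc1cc(O)c(CC=C(C)C)c2c1C[C@H](O)[C@@H](c1ccc(O)cc1)O2 | target

Total step count: 12. Longest linear sequence: 9 steps (steps 1 to 7, 11 and 12, from 5-methoxyresorcinol).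

Steps most likely to fail

1. Step 11 (proposed new method). What may go wrong:
- the ylide collapses by 1,2-proton shift before it reaches the aldehyde, giving plain O–H insertion;
- the carbene is intercepted by the lactol hydroxyl of 14 or by the prenyl alkene;
- the diazo compound is protonated by the phosphoric acid;
- facial control by the acid is poor.

Fallback with known chemistry, setting out from alcohol 8 and coming back at target 21. Alcohol 8 is oxidised with Dess–Martin periodinane to aldehyde 9. Aldehyde 9, diazo compound 18, Rh2(OAc)4 (1 mol %) and a chiral sulfide (isothiocineole, C10H18S, enantiomer chosen for the (2S,3S) product) are combined in a catalytic asymmetric sulfur-ylide epoxidation of Corey–Chaykovsky type, which forms the C2–C3 bond and gives the trans-epoxide (2S,3S)-2-[4-(triisopropylsilyloxy)phenyl]-3-{[6-methoxy-2,4-bis(methoxymethoxy)-3-(3-methylbut-2-en-1-yl)phenyl]methyl}oxirane F1. Camphorsulfonic acid in CH2Cl2 at low temperature should then let the C8a ether oxygen open the epoxide at the benzylic carbon with inversion (6-endo, O1–C2 bond) and loss of its methoxymethyl group, giving (2R,3S)-7-O-methoxymethyl-4'-O-triisopropylsilyl-8-prenylafzelechin 5-methyl ether F2. Dilute aqueous HCl in THF removes the remaining acetal to give (2R,3S)-4'-O-triisopropylsilyl-8-prenylafzelechin 5-methyl ether F3, and n-Bu4NF with AcOH gives 21.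

2. Step 3. What may go wrong: deprotonation at the benzylic and allylic CH2 of the prenyl group competes with ring lithiation, and the hindered aryllithium opens the epoxide slowly.

Fallback, setting out from 5 and coming back at 8. Compound 5 is brominated at its free ring position with NBS in MeCN at –20 °C; electrophilic substitution on the trialkoxyarene should be faster than attack on the alkene. This gives 2-bromo-1-methoxy-3,5-bis(methoxymethoxy)-4-(3-methylbut-2-en-1-yl)benzene F4. Bromine–lithium exchange with t-BuLi in THF at –78 °C then gives aryllithium 7 without any acid–base chemistry at the prenyl CH2, and ethylene oxide (with BF3·OEt2 if the opening is slow) gives 8.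

3. Step 5. What may go wrong: during the acidic acetal hydrolysis the freed phenols add to the protonated prenyl alkene (chroman formation), or the alkene is hydrated.

Fallback that replaces hydrolysis by a protecting-group exchange under buffered, non-protic conditions, setting out from 10 and coming back at 11. Acid 10 is treated with TMSOTf and 2,2'-bipyridyl in MeCN at 0 °C, which should convert the aryl methoxymethyl ethers into trimethylsilyl ethers and the acid into its silyl ester, giving trimethylsilyl 2-[6-methoxy-3-(3-methylbut-2-en-1-yl)-2,4-bis(trimethylsilyloxy)phenyl]acetate F5. Neutral aqueous work-up cleaves the Si–O bonds to give 11, which is lactonised with EDC·HCl as in step 5.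

Further compounds
F1 | step 11 | (2S,3S)-2-[4-(triisopropylsilyloxy)phenyl]-3-{[6-methoxy-2,4-bis(methoxymethoxy)-3-(3-methylbut-2-en-1-yl)phenyl]methyl}oxirane | COc1cc(OCOC)c(CC=C(C)C)c(OCOC)c1C[C@@H]1O[C@H]1c1ccc(O[Si](C(C)C)(C(C)C)C(C)C)cc1
F2 | step 11 | (2R,3S)-7-O-methoxymethyl-4'-O-triisopropylsilyl-8-prenylafzelechin 5-methyl ether | COc1cc(OCOC)c(CC=C(C)C)c2c1C[C@H](O)[C@@H](c1ccc(O[Si](C(C)C)(C(C)C)C(C)C)cc1)O2
F3 | step 11 | (2R,3S)-4'-O-triisopropylsilyl-8-prenylafzelechin 5-methyl ether | COc1cc(O)c(CC=C(C)C)c2c1C[C@H](O)[C@@H](c1ccc(O[Si](C(C)C)(C(C)C)C(C)C)cc1)O2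
F4 | step 3 | 2-bromo-1-methoxy-3,5-bis(methoxymethoxy)-4-(3-methylbut-2-en-1-yl)benzene | COc1cc(OCOC)c(CC=C(C)C)c(OCOC)c1Br
F5 | step 5 | trimethylsilyl 2-[6-methoxy-3-(3-methylbut-2-en-1-yl)-2,4-bis(trimethylsilyloxy)phenyl]acetate | COc1cc(O[Si](C)(C)C)c(CC=C(C)C)c(O[Si](C)(C)C)c1CC(=O)O[Si](C)(C)C
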